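## The problem

The target 26 is (2S,3S)-2-(3,4-dihydroxyphenyl)-3-(4-hydroxy-2-oxo-2H-pyran-6-yl)-6-[(E)-2-(4-hydroxyphenyl)ethenyl]-2,3-dihydro-4H-furo[3,2-c]pyran-4-one. Dihydrofuran ring A (O1, C2, C3, C3a, C7a) is fused through the C3a=C7a double bond to 2-pyranone ring B (C4 carbonyl, O5, C6, C7), which carries the 4-hydroxystyryl arm on C6. C2 bears the catechol and C3 bears the 4-hydroxy-2-pyranone ring C through C6′. The only stereocentres are C2 and C3, adjacent and trans; nothing else in the molecule can relay chirality to them, so they must be set together and in absolute terms by a reagent- or catalyst-controlled step. C3 is the fragile point: its hydrogen lies next to every carbonyl that can serve to build ring C, and O1, a vinylogous carboxylate oxygen, is β to it, so base can open ring A by elimination and reclose it, which would erase both centres at once. C2 is a benzylic ether of an electron-rich arene and ionises in strong acid, while the catechol, the styrylpyranone and the two enol lactones call for a buffered, non-oxidising final deprotection. The enabling feature is that O1 and the C4 carbonyl are attached to the two carbons of one double bond (C7a and C3a), the pattern left when a hydroxyl oxygen and carbon monoxide add across an alkyne. Ring A together with C4 therefore maps onto a homopropargylic alcohol and CO, with C2 and C3 lying outside the alkyne where acyclic stereocontrol can reach them.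

## Retrosynthesis

Locants C2, C3, C3a, C4, O5, C6, C7, C7a and the primed ring C locants always refer to the target.

**Phenol unmasking (26 from 25).** Only three O–Si bonds are cut. Silyl ethers are preferred to methyl, benzyl or acetal protection because their removal by buffered fluoride touches neither the styryl double bond, the benzylic C2–O1 bond nor the lactones. Compound 25 is the complete skeleton, and the forward step only has to avoid free phenoxide.

**Rings B and C (25 from 23 through 24).** The two lactone C–O bonds are cut: O1′–C2′ of ring C and O5–C4 of ring B. Ring C opens to the β-keto dioxinone 23, a masked acylketene. Ring B opens to a δ-keto-β-alkoxy enoate in which the ring A double bond holds the C4 ester and the C7 methylene cis. Both closures are redox-neutral C–O bond formations needing only heat and an amine base. Cutting ring B at carbon, or building the styryl arm by condensation on a C6 methyl group, would require strong base on a compound with an activated C3–H. Ring C is closed first so that base is applied only when C3 no longer has a carbonyl neighbour. Two rings are removed in one operation.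

**Ring C carbon chain (23 from 19 and 21, via 22).** The C5′–C6′ bond is cut, with the C6′ ketone traced to the aldol carbinol 22. Four of the five ring C carbons come from the silyl dienol ether 21 of a commercial dioxinone (20), and C6′ comes from the aldehyde of 19. A Lewis acid vinylogous aldol is chosen over acylation of a dienolate, since a strongly basic nucleophile would deprotonate the C7 methylene or C3 of the keto aldehyde. The forward step must discriminate the aldehyde from the enone.

**Oxidation levels (19 from 17, via 18).** No skeletal bond is cut. The C6 ketone and the aldehyde are traced to a TES-protected allylic carbinol and a TBS-protected primary alcohol. This is required by the key step: a C6 ketone would be a β,γ-alkynyl ketone prone to allenone and furan formation, and a free aldehyde on the future C3 would be epimerisable. The carbinol configuration at the future C6 is immaterial.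

**Ring A and C4 (17 from 14, 15 and 16).** This is the central cut: O1–C7a and C3a–C4. Compared with cuts at C2–C3 or C3–C3a, it leaves both stereocentres in an acyclic precursor. The ring closure then cannot scramble them, and C4 arrives from carbon monoxide (15) at the ester level with methanol (16). The precursor 14 has no ring other than the arenes. The forward reaction must close only from the hydroxyl on the future C2 and capture CO before protonolysis.

**Stereocentres (14 from 10 and 12, via 13).** The C2–C3 bond is cut. An allenylzinc reagent (13) generated from the enantioenriched propargylic mesylate 10 adds to the achiral aldehyde 12. The C3 configuration is transferred from the mesylate and the C2 configuration follows from the anti preference of the cyclic transition state. One catalyst-set carbinol thus controls both centres, and the two halves of the molecule are joined in the same step.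

**Mesylate (10 from 9, 8, 7, then 5 and 6).** The bond between the alkyne and the carbinol carbon is cut, leading to the terminal alkyne 5 and commercial aldehyde 6. The configuration is set by transfer hydrogenation of ynone 8 and not by direct asymmetric alkynylation, because 5 is the valuable partner and 6 is enolisable. The forward sequence needs one reliable enantioselective reduction.

**Enyne arm (5 from 4, from 2 and 3; 2 from 1; 12 from 11).** The C6–C7 bond is cut. A Barbier propargylation of the silylated cinnamaldehyde 2 with propargyl bromide (3) supplies C6, C7, C7a and C3a in one step from commercial 1. Aldehyde 12 comes from commercial 11 by silylation.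

## Roads not taken

**Alternative 1:** Ring A is cut at C3–C3a, C2–C3 and O1–C2, so that the silylated styrylpyranone A2 (ring B complete), the ring C aldehyde A3 and a benzylic sulfonium salt A4 would be merged into A1.
- *Forward step:* Knoevenagel condensation of A2 with A3, conjugate addition of the ylide from A4 to the alkylidene, and displacement of the sulfide by the enolate oxygen.
- *Merits:* the highest convergence of all routes, rings B and C bought essentially ready-made, the trans arrangement expected from the betaine closure, and a route roughly half as long as the chosen one.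
- *Weak points:* both stereocentres are created in one intermolecular step with no resident chirality, so the absolute configuration would rest on a chiral sulfide whose behaviour with a highly electrophilic alkylidene pyrandione is not established. Such alkylidenes also tend to take up a second molecule of the hydroxypyranone. A3 is an electron-poor, hydration-prone aldehyde. The acetal on ring C of A1 has to be removed with acid in the presence of the ionisable C2–O1 bond.
- *Comparison:* in step count this road is clearly better. The chosen plan sets against it absolute and relative control by a propargylation of known stereochemical course, and ring closures that can each be checked separately.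

**Alternative 2:** The C3–C3a bond is made by a 1,2-shift. The pyranopyrandione A6 would be treated with PhI(OAc)2 (a trivalent iodine reagent) in acidic trimethyl orthoformate, so that the ring-fusion carbon migrates from the ketone carbon to the neighbouring methylene and the ketone carbon becomes the C3 ester of A5.
- *Merits:* A6 is only a few steps from cheap materials, ring B is present from the start, the resident C2 centre directs C3, and the trans ester is the natural outcome.
- *Weak points:* in the precedent for this contraction the migrating carbon belongs to an electron-rich arene, whereas here it is the electron-poor α-carbon of a pyranone, so acetoxylation or dehydrogenation may win. The C2 centre of A6 is labile by reversible oxa-Michael opening, which puts its enantiopurity in doubt. The styryl arm must afterwards be built by a strongly basic condensation at the C6 methyl group beside an epimerisable C3 ester, and the catechol acetates of A5 would not survive that.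
- *Comparison:* this road is better in cost of materials and in having ring B early. The chosen plan answers with a key step of established type and with a styryl arm that is in place before any ring is formed.

**Alternative 3:** Ring B is cut at C7a–C7 and O5–C6. The dihydrofuran acid A8 would be annulated with the silylated enyne A9 under [Cp*RhCl2]2 and Ag2CO3 by carboxylate-directed activation of the C7a–H bond, alkyne insertion and C–O bond formation, giving A7.
- *Merits:* ring B and the styryl arm are made in a single step, with no carbinol to protect, deprotect and oxidise. In this respect it is better than the chosen plan, which spends four operations on C6.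
- *Weak points:* A8 already contains ring A with both stereocentres, so the hard problem is moved and not solved. Hot, oxidising silver conditions invite dehydrogenation of the dihydrofuran to a furan and epimerisation at the C3 ester. Regiocontrol is bought with a silyl group on C7 of A7 that costs a further step, and ring C still has to be built from the ester.
- *Comparison:* the chosen plan needs more functional-group steps for ring B, but it delivers ring A, C4 and both stereocentres in a form whose later ring closures are simple lactonisations.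

Key step: step 10

Remark on the chemistry: the carbinol carbon that becomes C6 is carried as a mixture of both configurations in 4, 5, 7–10, 13, 14, 17 and 18, and the carbinol formed in step 14 likewise in 22. Both are erased by oxidation, so these centres are left undefined in the SMILES. TBS = tert-butyldimethylsilyl, TES = triethylsilyl, TBSO and TESO the corresponding silyloxy groups.

## Route

Step 1
Reactants: 1 (E)-4-hydroxycinnamaldehyde
Product: 2 (E)-3-[4-(TBSO)phenyl]prop-2-enal
Conditions: TBSCl, imidazole, DMF, rt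
Reagents that add atoms: tert-butyldimethylsilyl chloride, CC(C)(C)[Si](C)(C)Cl
Why: Standard silylation of a phenol; the enal is not affected.

Step 2
Reactants: 2 (E)-3-[4-(TBSO)phenyl]prop-2-enal; 3 propargyl bromide
Product: 4 (E)-1-[4-(TBSO)phenyl]hex-1-en-5-yn-3-ol (racemic)
Conditions: Zn dust, THF/sat. aq NH4Cl, 0 °C to rt
Reagents that add atoms: none
Why: Zinc Barbier propargylation; the organozinc formed in the flask adds 1,2 to the enal through an SE2′ transition state and should give mainly the homopropargylic alcohol. The new carbinol centre is left racemic on purpose because it is oxidised in step 12.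

Step 3
Reactants: 4 (E)-1-[4-(TBSO)phenyl]hex-1-en-5-yn-3-ol
Product: 5 triethyl{[(E)-1-[4-(TBSO)phenyl]hex-1-en-5-yn-3-yl]oxy}silane
Conditions: TESCl, imidazole, CH2Cl2, 0 °C
Reagents that add atoms: triethylsilyl chloride, CC[Si](Cl)(CC)CC
Why: Silylation of a secondary alcohol; TES is chosen so that this ether can later be removed with buffered HF, which spares the aryl silyl ethers and the ionisable allylic position.

Step 4
Reactants: 5 triethyl{[(E)-1-[4-(TBSO)phenyl]hex-1-en-5-yn-3-yl]oxy}silane; 6 (tert-butyldimethylsilyloxy)acetaldehyde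
Product: 7 (E)-1-(TBSO)-8-[4-(TBSO)phenyl]-6-(TESO)oct-7-en-3-yn-2-ol (mixture of stereoisomers)
Conditions: n-BuLi, THF, −78 °C; then 6, −78 to −40 °C
Reagents that add atoms: none
Why: Lithiation of the terminal alkyne and addition to an aldehyde; silyl ethers are stable to n-BuLi at −78 °C. The new carbinol configuration is irrelevant because it is erased in step 5.

Step 5
Reactants: 7 (E)-1-(TBSO)-8-[4-(TBSO)phenyl]-6-(TESO)oct-7-en-3-yn-2-ol
Product: 8 (E)-1-(TBSO)-8-[4-(TBSO)phenyl]-6-(TESO)oct-7-en-3-yn-2-one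
Conditions: Dess–Martin periodinane, NaHCO3, CH2Cl2, 0 °C to rt
Reagents that add atoms: none
Why: Dess–Martin oxidation of a propargylic alcohol; the buffered, non-basic medium avoids ynone-to-allenone isomerisation.

Step 6
Reactants: 8 (E)-1-(TBSO)-8-[4-(TBSO)phenyl]-6-(TESO)oct-7-en-3-yn-2-one
Product: 9 (2S,7E)-1-(TBSO)-8-[4-(TBSO)phenyl]-6-(TESO)oct-7-en-3-yn-2-ol
Conditions: Ru[(R,R)-TsDPEN](p-cymene) (2 mol %), i-PrOH, rt
Reagents that add atoms: none
Why: Noyori asymmetric transfer hydrogenation of an alkynyl ketone; the alkynyl group acts as the π substituent in the transition state, so the (R,R) catalyst should deliver hydride to the face giving the 2S alcohol. The descriptor is S because the CH2OTBS group outranks the alkynyl group; the sense follows the model for alkynyl methyl ketones and is to be confirmed before material is committed.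

Step 7
Reactants: 9 (2S,7E)-1-(TBSO)-8-[4-(TBSO)phenyl]-6-(TESO)oct-7-en-3-yn-2-ol
Product: 10 (2S,7E)-1-(TBSO)-8-[4-(TBSO)phenyl]-6-(TESO)oct-7-en-3-yn-2-yl methanesulfonate
Conditions: MsCl, Et3N, CH2Cl2, −78 to 0 °C
Reagents that add atoms: methanesulfonyl chloride, CS(=O)(=O)Cl
Why: Mesylation of a secondary propargylic alcohol with retention at carbon; the mesylate is used without chromatography.

Step 8
Reactants: 11 3,4-dihydroxybenzaldehyde
Product: 12 3,4-bis(TBSO)benzaldehyde
Conditions: TBSCl, imidazole, DMF, rt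
Reagents that add atoms: tert-butyldimethylsilyl chloride, CC(C)(C)[Si](C)(C)Cl
Why: Standard bis-silylation of a catechol.

Step 9
Reactants: 10 (2S,7E)-1-(TBSO)-8-[4-(TBSO)phenyl]-6-(TESO)oct-7-en-3-yn-2-yl methanesulfonate; 12 3,4-bis(TBSO)benzaldehyde
Product: 14 (1S,2R,7E)-1-[3,4-bis(TBSO)phenyl]-2-[(TBSO)methyl]-8-[4-(TBSO)phenyl]-6-(TESO)oct-7-en-3-yn-1-ol, via allenylzinc reagent 13 (not isolated)
Conditions: Pd(OAc)2 (5 mol %), PPh3 (5 mol %), Et2Zn (3 equiv), THF, −78 to −20 °C
Reagents that add atoms: none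
Why: Marshall propargylation: zerovalent palladium displaces the mesylate anti (SN2′), transmetalation with Et2Zn gives allenylzinc 13, and 13 adds to the aldehyde through a cyclic SE2′ transition state. The future C3 is set by transfer of the mesylate configuration with overall inversion (2S mesylate to 2R), and the future C2 by the anti preference of the cyclic transition state, in which the aryl group of the aldehyde avoids the CH2OTBS group.

Step 10
Reactants: 14 (1S,2R,7E)-1-[3,4-bis(TBSO)phenyl]-2-[(TBSO)methyl]-8-[4-(TBSO)phenyl]-6-(TESO)oct-7-en-3-yn-1-ol; 15 carbon monoxide; 16 methanol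
Product: 17 methyl (4R,5S)-5-[3,4-bis(TBSO)phenyl]-4-[(TBSO)methyl]-2-[(E)-4-[4-(TBSO)phenyl]-2-(TESO)but-3-en-1-yl]-4,5-dihydrofuran-3-carboxylate
Conditions: PdCl2(MeCN)2 (10 mol %), p-benzoquinone (1.5 equiv), CO (1 atm), MeOH/CH2Cl2, 0 °C to rt
Reagents that add atoms: none
Why: Divalent palladium binds the internal alkyne of 14 and the hydroxyl on the future C2 adds to the distal alkyne carbon in a 5-endo-dig oxypalladation (O1–C7a), the only closure open to a 3-yn-1-ol because the 4-exo alternative is strained. The resulting cyclic vinylpalladium species at C3a inserts CO and the acylpalladium is cleaved by methanol (C3a–C4), giving ester 17 and zerovalent palladium, which p-benzoquinone returns to the divalent state. The closest known reaction type is the palladium-catalysed oxidative heterocyclisation–alkoxycarbonylation of 3-yn-1-ols and 3-yne-1,2-diols to dihydrofuran- and furan-3-carboxylates. No stereocentre is formed: C2 and C3 are sp3 carbons between the hydroxyl and the alkyne and are carried over unchanged, the trans arrangement of 17 following from the anti configuration of 14. The selectivity needed is chemo- and regioselectivity: only one hydroxyl is free, so the alkyne cannot be attacked from its other side by the oxygen on the future C6, and the silyl ethers are too weak as nucleophiles to compete. p-Benzoquinone is preferred to CuCl2 as terminal oxidant because no HCl accumulates, which protects the TES ether and the allylic position, and methanol at 0 °C under CO favours CO capture of the vinylpalladium species over protonolysis.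

Step 11
Reactants: 17 methyl (4R,5S)-5-[3,4-bis(TBSO)phenyl]-4-[(TBSO)methyl]-2-[(E)-4-[4-(TBSO)phenyl]-2-(TESO)but-3-en-1-yl]-4,5-dihydrofuran-3-carboxylate
Product: 18 methyl (4R,5S)-5-[3,4-bis(TBSO)phenyl]-2-[(E)-2-hydroxy-4-[4-(TBSO)phenyl]but-3-en-1-yl]-4-(hydroxymethyl)-4,5-dihydrofuran-3-carboxylate
Conditions: HF·pyridine, pyridine, THF, 0 °C to rt
Reagents that add atoms: none
Why: Acidic fluoride cleaves the primary alkyl TBS ether and the secondary TES ether much faster than aryl TBS ethers, whose oxygen is a poor proton acceptor. The pyridine buffer should keep the liberated allylic alcohol from ionising.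

Step 12
Reactants: 18 methyl (4R,5S)-5-[3,4-bis(TBSO)phenyl]-2-[(E)-2-hydroxy-4-[4-(TBSO)phenyl]but-3-en-1-yl]-4-(hydroxymethyl)-4,5-dihydrofuran-3-carboxylate
Product: 19 methyl (4S,5S)-5-[3,4-bis(TBSO)phenyl]-4-formyl-2-[(E)-4-[4-(TBSO)phenyl]-2-oxobut-3-en-1-yl]-4,5-dihydrofuran-3-carboxylate
Conditions: Dess–Martin periodinane (3 equiv), NaHCO3, CH2Cl2, 0 °C to rt
Reagents that add atoms: none
Why: Dess–Martin oxidation of both alcohols in one operation; the neutral buffered medium should leave the aldehyde α-carbon (the future C3) untouched. The descriptor at C4 changes from R to S only because the formyl group outranks C5.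

Step 13
Reactants: 20 2,2,6-trimethyl-4H-1,3-dioxin-4-one
Product: 21 trimethyl[(2,2-dimethyl-6-methylidene-6H-1,3-dioxin-4-yl)oxy]silane
Conditions: LDA, THF, −78 °C; then TMSCl
Reagents that add atoms: trimethylsilyl chloride, C[Si](C)(C)Cl
Why: Deprotonation at the C6 methyl group and O-silylation of the dienolate, the standard preparation of this silyl dienol ether.

Step 14
Reactants: 19 methyl (4S,5S)-5-[3,4-bis(TBSO)phenyl]-4-formyl-2-[(E)-4-[4-(TBSO)phenyl]-2-oxobut-3-en-1-yl]-4,5-dihydrofuran-3-carboxylate; 21 trimethyl[(2,2-dimethyl-6-methylidene-6H-1,3-dioxin-4-yl)oxy]silane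
Product: 22 methyl (4R,5S)-5-[3,4-bis(TBSO)phenyl]-4-[2-(2,2-dimethyl-4-oxo-4H-1,3-dioxin-6-yl)-1-hydroxyethyl]-2-[(E)-4-[4-(TBSO)phenyl]-2-oxobut-3-en-1-yl]-4,5-dihydrofuran-3-carboxylate (both carbinol epimers)
Conditions: BF3·OEt2, CH2Cl2, −78 °C; aq NaHCO3
Reagents that add atoms: none
Why: Vinylogous Mukaiyama aldol: the terminal carbon of the dienol ether attacks the BF3-activated aldehyde, which is far more electrophilic than the enone or the ester. The non-basic conditions avoid deprotonation at C3 or C7; the new carbinol centre is not controlled because it is oxidised in step 15.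

Step 15
Reactants: 22 methyl (4R,5S)-5-[3,4-bis(TBSO)phenyl]-4-[2-(2,2-dimethyl-4-oxo-4H-1,3-dioxin-6-yl)-1-hydroxyethyl]-2-[(E)-4-[4-(TBSO)phenyl]-2-oxobut-3-en-1-yl]-4,5-dihydrofuran-3-carboxylate
Product: 23 methyl (4S,5S)-5-[3,4-bis(TBSO)phenyl]-4-[2-(2,2-dimethyl-4-oxo-4H-1,3-dioxin-6-yl)acetyl]-2-[(E)-4-[4-(TBSO)phenyl]-2-oxobut-3-en-1-yl]-4,5-dihydrofuran-3-carboxylate
Conditions: Dess–Martin periodinane, NaHCO3, CH2Cl2, 0 °C to rt
Reagents that add atoms: none
Why: Dess–Martin oxidation of a β-hydroxy carbonyl-type compound to the 1,3-dicarbonyl system, again without base.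

Step 16
Reactants: 23 methyl (4S,5S)-5-[3,4-bis(TBSO)phenyl]-4-[2-(2,2-dimethyl-4-oxo-4H-1,3-dioxin-6-yl)acetyl]-2-[(E)-4-[4-(TBSO)phenyl]-2-oxobut-3-en-1-yl]-4,5-dihydrofuran-3-carboxylate
Product: 25 (2S,3S)-2-[3,4-bis(TBSO)phenyl]-3-(4-hydroxy-2-oxo-2H-pyran-6-yl)-6-[(E)-2-[4-(TBSO)phenyl]ethenyl]-2,3-dihydro-4H-furo[3,2-c]pyran-4-one, via ring C hydroxypyranone keto ester 24 (not isolated)
Conditions: PhMe (dilute), 110 °C; cool, then DBU, THF, rt
Reagents that add atoms: none
Why: Thermal retro-[4+2] of the dioxinone releases acetone and an acylketene, which is trapped by the enol oxygen of the neighbouring ketone to give the 4-hydroxy-2-pyranone ring C (24). DBU then enolises the C6 ketone towards C7 and the enol oxygen attacks the C4 ester (6-exo-trig lactonisation with loss of methanol), closing ring B. Base is applied only now, when C3 has no carbonyl neighbour.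

Step 17
Reactants: 25 (2S,3S)-2-[3,4-bis(TBSO)phenyl]-3-(4-hydroxy-2-oxo-2H-pyran-6-yl)-6-[(E)-2-[4-(TBSO)phenyl]ethenyl]-2,3-dihydro-4H-furo[3,2-c]pyran-4-one
Product: 26 (2S,3S)-2-(3,4-dihydroxyphenyl)-3-(4-hydroxy-2-oxo-2H-pyran-6-yl)-6-[(E)-2-(4-hydroxyphenyl)ethenyl]-2,3-dihydro-4H-furo[3,2-c]pyran-4-one
Conditions: TBAF, AcOH, THF, 0 °C
Reagents that add atoms: none
Why: Fluoride cleavage of the three aryl silyl ethers; acetic acid buffers the phenoxides so that the catechol, the lactones and C3 are not exposed to free base.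

## Compound list

1 | (E)-4-hydroxycinnamaldehyde | O=C/C=C/c1ccc(O)cc1 | starting material
2 | (E)-3-[4-(tert-butyldimethylsilyloxy)phenyl]prop-2-enal | O=C/C=C/c1ccc(O[Si](C)(C)C(C)(C)C)cc1 | intermediate
3 | propargyl bromide | C#CCBr | starting material
4 | (E)-1-[4-(tert-butyldimethylsilyloxy)phenyl]hex-1-en-5-yn-3-ol, racemic | OC(CC#C)/C=C/c1ccc(O[Si](C)(C)C(C)(C)C)cc1 | intermediate
5 | triethyl{[(E)-1-[4-(tert-butyldimethylsilyloxy)phenyl]hex-1-en-5-yn-3-yl]oxy}silane, racemic | CC[Si](CC)(CC)OC(CC#C)/C=C/c1ccc(O[Si](C)(C)C(C)(C)C)cc1 | intermediate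
6 | (tert-butyldimethylsilyloxy)acetaldehyde | CC(C)(C)[Si](C)(C)OCC=O | starting material
7 | (E)-1-(tert-butyldimethylsilyloxy)-8-[4-(tert-butyldimethylsilyloxy)phenyl]-6-(triethylsilyloxy)oct-7-en-3-yn-2-ol, stereoisomer mixture | CC(C)(C)[Si](C)(C)OCC(O)C#CCC(O[Si](CC)(CC)CC)/C=C/c1ccc(O[Si](C)(C)C(C)(C)C)cc1 | intermediate
8 | (E)-1-(tert-butyldimethylsilyloxy)-8-[4-(tert-butyldimethylsilyloxy)phenyl]-6-(triethylsilyloxy)oct-7-en-3-yn-2-one | CC(C)(C)[Si](C)(C)OCC(=O)C#CCC(O[Si](CC)(CC)CC)/C=C/c1ccc(O[Si](C)(C)C(C)(C)C)cc1 | intermediate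
9 | (2S,7E)-1-(tert-butyldimethylsilyloxy)-8-[4-(tert-butyldimethylsilyloxy)phenyl]-6-(triethylsilyloxy)oct-7-en-3-yn-2-ol, both C6 epimers | CC(C)(C)[Si](C)(C)OC[C@@H](O)C#CCC(O[Si](CC)(CC)CC)/C=C/c1ccc(O[Si](C)(C)C(C)(C)C)cc1 | intermediate
10 | (2S,7E)-1-(tert-butyldimethylsilyloxy)-8-[4-(tert-butyldimethylsilyloxy)phenyl]-6-(triethylsilyloxy)oct-7-en-3-yn-2-yl methanesulfonate | CC(C)(C)[Si](C)(C)OC[C@@H](OS(C)(=O)=O)C#CCC(O[Si](CC)(CC)CC)/C=C/c1ccc(O[Si](C)(C)C(C)(C)C)cc1 | intermediate
11 | 3,4-dihydroxybenzaldehyde | O=Cc1ccc(O)c(O)c1 | starting material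
12 | 3,4-bis(tert-butyldimethylsilyloxy)benzaldehyde | O=Cc1ccc(O[Si](C)(C)C(C)(C)C)c(O[Si](C)(C)C(C)(C)C)c1 | intermediate
13 | ethyl[(aS,7E)-1-(tert-butyldimethylsilyloxy)-8-[4-(tert-butyldimethylsilyloxy)phenyl]-6-(triethylsilyloxy)octa-2,3,7-trien-4-yl]zinc (zinc anti to the departed mesylate) | [H]C(CO[Si](C)(C)C(C)(C)C)=[C@@]=C([Zn]CC)CC(O[Si](CC)(CC)CC)/C=C/c1ccc(O[Si](C)(C)C(C)(C)C)cc1 | intermediate (not isolated)
14 | (1S,2R,7E)-1-[3,4-bis(tert-butyldimethylsilyloxy)phenyl]-2-[(tert-butyldimethylsilyloxy)methyl]-8-[4-(tert-butyldimethylsilyloxy)phenyl]-6-(triethylsilyloxy)oct-7-en-3-yn-1-ol | O[C@@H]([C@@H](CO[Si](C)(C)C(C)(C)C)C#CCC(O[Si](CC)(CC)CC)/C=C/c1ccc(O[Si](C)(C)C(C)(C)C)cc1)c1ccc(O[Si](C)(C)C(C)(C)C)c(O[Si](C)(C)C(C)(C)C)c1 | intermediate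
15 | carbon monoxide | [C-]#[O+] | starting material
16 | methanol | CO | starting material
17 | methyl (4R,5S)-5-[3,4-bis(tert-butyldimethylsilyloxy)phenyl]-4-[(tert-butyldimethylsilyloxy)methyl]-2-[(E)-4-[4-(tert-butyldimethylsilyloxy)phenyl]-2-(triethylsilyloxy)but-3-en-1-yl]-4,5-dihydrofuran-3-carboxylate | CC(C)(C)[Si](C)(C)OC[C@H]1C(C(=O)OC)=C(CC(O[Si](CC)(CC)CC)/C=C/c2ccc(O[Si](C)(C)C(C)(C)C)cc2)O[C@@H]1c1ccc(O[Si](C)(C)C(C)(C)C)c(O[Si](C)(C)C(C)(C)C)c1 | intermediate
18 | methyl (4R,5S)-5-[3,4-bis(tert-butyldimethylsilyloxy)phenyl]-2-[(E)-2-hydroxy-4-[4-(tert-butyldimethylsilyloxy)phenyl]but-3-en-1-yl]-4-(hydroxymethyl)-4,5-dihydrofuran-3-carboxylate | OC[C@H]1C(C(=O)OC)=C(CC(O)/C=C/c2ccc(O[Si](C)(C)C(C)(C)C)cc2)O[C@@H]1c1ccc(O[Si](C)(C)C(C)(C)C)c(O[Si](C)(C)C(C)(C)C)c1 | intermediate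
19 | methyl (4S,5S)-5-[3,4-bis(tert-butyldimethylsilyloxy)phenyl]-4-formyl-2-[(E)-4-[4-(tert-butyldimethylsilyloxy)phenyl]-2-oxobut-3-en-1-yl]-4,5-dihydrofuran-3-carboxylate | O=C[C@H]1C(C(=O)OC)=C(CC(=O)/C=C/c2ccc(O[Si](C)(C)C(C)(C)C)cc2)O[C@@H]1c1ccc(O[Si](C)(C)C(C)(C)C)c(O[Si](C)(C)C(C)(C)C)c1 | intermediate
20 | 2,2,6-trimethyl-4H-1,3-dioxin-4-one | CC1=CC(=O)OC(C)(C)O1 | starting material
21 | trimethyl[(2,2-dimethyl-6-methylidene-6H-1,3-dioxin-4-yl)oxy]silane | C=C1C=C(O[Si](C)(C)C)OC(C)(C)O1 | intermediate
22 | methyl (4R,5S)-5-[3,4-bis(tert-butyldimethylsilyloxy)phenyl]-4-[2-(2,2-dimethyl-4-oxo-4H-1,3-dioxin-6-yl)-1-hydroxyethyl]-2-[(E)-4-[4-(tert-butyldimethylsilyloxy)phenyl]-2-oxobut-3-en-1-yl]-4,5-dihydrofuran-3-carboxylate, both carbinol epimers | OC(CC1=CC(=O)OC(C)(C)O1)[C@H]1C(C(=O)OC)=C(CC(=O)/C=C/c2ccc(O[Si](C)(C)C(C)(C)C)cc2)O[C@@H]1c1ccc(O[Si](C)(C)C(C)(C)C)c(O[Si](C)(C)C(C)(C)C)c1 | intermediate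
23 | methyl (4S,5S)-5-[3,4-bis(tert-butyldimethylsilyloxy)phenyl]-4-[2-(2,2-dimethyl-4-oxo-4H-1,3-dioxin-6-yl)acetyl]-2-[(E)-4-[4-(tert-butyldimethylsilyloxy)phenyl]-2-oxobut-3-en-1-yl]-4,5-dihydrofuran-3-carboxylate | O=C(CC1=CC(=O)OC(C)(C)O1)[C@H]1C(C(=O)OC)=C(CC(=O)/C=C/c2ccc(O[Si](C)(C)C(C)(C)C)cc2)O[C@@H]1c1ccc(O[Si](C)(C)C(C)(C)C)c(O[Si](C)(C)C(C)(C)C)c1 | intermediate
24 | methyl (4S,5S)-5-[3,4-bis(tert-butyldimethylsilyloxy)phenyl]-4-(4-hydroxy-2-oxo-2H-pyran-6-yl)-2-[(E)-4-[4-(tert-butyldimethylsilyloxy)phenyl]-2-oxobut-3-en-1-yl]-4,5-dihydrofuran-3-carboxylate | O=c1cc(O)cc([C@H]2C(C(=O)OC)=C(CC(=O)/C=C/c3ccc(O[Si](C)(C)C(C)(C)C)cc3)O[C@@H]2c2ccc(O[Si](C)(C)C(C)(C)C)c(O[Si](C)(C)C(C)(C)C)c2)o1 | intermediate (not isolated)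
25 | (2S,3S)-2-[3,4-bis(tert-butyldimethylsilyloxy)phenyl]-3-(4-hydroxy-2-oxo-2H-pyran-6-yl)-6-[(E)-2-[4-(tert-butyldimethylsilyloxy)phenyl]ethenyl]-2,3-dihydro-4H-furo[3,2-c]pyran-4-one | O=c1cc(O)cc([C@H]2c3c(cc(/C=C/c4ccc(O[Si](C)(C)C(C)(C)C)cc4)oc3=O)O[C@@H]2c2ccc(O[Si](C)(C)C(C)(C)C)c(O[Si](C)(C)C(C)(C)C)c2)o1 | intermediate
26 | (2S,3S)-2-(3,4-dihydroxyphenyl)-3-(4-hydroxy-2-oxo-2H-pyran-6-yl)-6-[(E)-2-(4-hydroxyphenyl)ethenyl]-2,3-dihydro-4H-furo[3,2-c]pyran-4-one | O=c1cc(O)cc([C@H]2c3c(cc(/C=C/c4ccc(O)cc4)oc3=O)O[C@@H]2c2ccc(O)c(O)c2)o1 | target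

## Step count and risks

Total: 17 steps. Longest linear sequence: 15 steps (steps 1–7, 9–12 and 14–17); steps 8 and 13 are single-step side branches.

**Step 10 (key step).** The most likely failures are:
- protonolysis of the vinylpalladium species before CO insertion, giving a non-carbonylated enol ether that adds methanol;
- diversion into the alkoxycarbonyl–palladium channel that leads to alkylidene lactones;
- premature loss of the TES group through traces of acid, which would open the competing closure from the oxygen on the future C6.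

Fallback: starting from 14, iodocyclisation (I2, NaHCO3, MeCN, 0 °C, 5-endo-dig) would give (2S,3R)-2-[3,4-bis(TBSO)phenyl]-3-[(TBSO)methyl]-4-iodo-5-[(E)-4-[4-(TBSO)phenyl]-2-(TESO)but-3-en-1-yl]-2,3-dihydrofuran F1. Methoxycarbonylation of this vinyl iodide (Pd(OAc)2, dppf, CO, MeOH, Et3N, DMF, 60 °C) then returns to the route at 17. The same two bonds are formed in two separate, known operations.

**Step 9.** The allenylzinc reagent may lose its silyloxy group by 1,4-elimination faster than it adds to an electron-rich aryl aldehyde. The anti selectivity or the chirality transfer may also erode if the allenylpalladium precursor equilibrates.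

Fallback: starting from 9, acylation (ClCO2Me, pyridine) would give (2S,7E)-1-(TBSO)-8-[4-(TBSO)phenyl]-6-(TESO)oct-7-en-3-yn-2-yl methyl carbonate F2. Copper-catalysed anti-SN2′ borylation (CuCl, NaOt-Bu, Xantphos, B2pin2, THF) would give the isolable 2-[(aR,7E)-1-(TBSO)-8-[4-(TBSO)phenyl]-6-(TESO)octa-2,3,7-trien-4-yl]-4,4,5,5-tetramethyl-1,3,2-dioxaborolane F3. Allenylboronates do not eliminate in this way, and F3 should add to 12 on warming through the same closed transition state, returning to the route at 14.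

**Step 11.** Once the TES group has left, the allylic carbinol next to the electron-rich styrene may ionise (allylic transposition or substitution). Aryl silyl ethers may be lost in part, and the free primary alcohol may lactonise onto the ester.

Fallback: starting from 17, PPTS in MeOH at 0 °C would remove only the TES group to give methyl (4R,5S)-5-[3,4-bis(TBSO)phenyl]-4-[(TBSO)methyl]-2-[(E)-2-hydroxy-4-[4-(TBSO)phenyl]but-3-en-1-yl]-4,5-dihydrofuran-3-carboxylate F4. MnO2 in CH2Cl2 would oxidise it at once to the enone, methyl (4R,5S)-5-[3,4-bis(TBSO)phenyl]-4-[(TBSO)methyl]-2-[(E)-4-[4-(TBSO)phenyl]-2-oxobut-3-en-1-yl]-4,5-dihydrofuran-3-carboxylate F5, which can no longer ionise. HF·pyridine would then free the primary alcohol, methyl (4R,5S)-5-[3,4-bis(TBSO)phenyl]-4-(hydroxymethyl)-2-[(E)-4-[4-(TBSO)phenyl]-2-oxobut-3-en-1-yl]-4,5-dihydrofuran-3-carboxylate F6, and Dess–Martin oxidation returns to the route at 19.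

**Step 14.** The dienol ether may add in a conjugate sense to the enone. The Lewis acid may also enolise the aldehyde, with epimerisation at the future C3 or β-elimination of O1.

Fallback: starting from 19, a vinylogous Reformatsky addition replaces the Lewis acid. 6-(Bromomethyl)-2,2-dimethyl-4H-1,3-dioxin-4-one F7 (from 20 by lithiation at the methyl group and bromination) with Zn dust in THF should add to the aldehyde only, returning to the route at 22.

**Step 16.** In the base stage, the anion of the new hydroxypyranone may add intermolecularly to the enone of another molecule before ring B has closed. The salt of 24 may also separate and stall the lactonisation.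

Fallback: starting from 23, the order of ring closures is reversed. DBU in THF closes ring B first to give 6-{2-[(2S,3S)-2-[3,4-bis(TBSO)phenyl]-4-oxo-6-[(E)-2-[4-(TBSO)phenyl]ethenyl]-2,3-dihydro-4H-furo[3,2-c]pyran-3-yl]-2-oxoethyl}-2,2-dimethyl-4H-1,3-dioxin-4-one F8, in which the enone is gone. Heating in toluene at 110 °C then closes ring C under neutral conditions, returning to the route at 25.

## Further compounds

F1 | step 10 | (2S,3R)-2-[3,4-bis(tert-butyldimethylsilyloxy)phenyl]-3-[(tert-butyldimethylsilyloxy)methyl]-4-iodo-5-[(E)-4-[4-(tert-butyldimethylsilyloxy)phenyl]-2-(triethylsilyloxy)but-3-en-1-yl]-2,3-dihydrofuran | CC(C)(C)[Si](C)(C)OC[C@H]1C(I)=C(CC(O[Si](CC)(CC)CC)/C=C/c2ccc(O[Si](C)(C)C(C)(C)C)cc2)O[C@@H]1c1ccc(O[Si](C)(C)C(C)(C)C)c(O[Si](C)(C)C(C)(C)C)c1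
F2 | step 9 | (2S,7E)-1-(tert-butyldimethylsilyloxy)-8-[4-(tert-butyldimethylsilyloxy)phenyl]-6-(triethylsilyloxy)oct-7-en-3-yn-2-yl methyl carbonate | CC(C)(C)[Si](C)(C)OC[C@@H](OC(=O)OC)C#CCC(O[Si](CC)(CC)CC)/C=C/c1ccc(O[Si](C)(C)C(C)(C)C)cc1
F3 | step 9 | 2-[(aR,7E)-1-(tert-butyldimethylsilyloxy)-8-[4-(tert-butyldimethylsilyloxy)phenyl]-6-(triethylsilyloxy)octa-2,3,7-trien-4-yl]-4,4,5,5-tetramethyl-1,3,2-dioxaborolane | [H]C(CO[Si](C)(C)C(C)(C)C)=[C@@]=C(B1OC(C)(C)C(C)(C)O1)CC(O[Si](CC)(CC)CC)/C=C/c1ccc(O[Si](C)(C)C(C)(C)C)cc1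
F4 | step 11 | methyl (4R,5S)-5-[3,4-bis(tert-butyldimethylsilyloxy)phenyl]-4-[(tert-butyldimethylsilyloxy)methyl]-2-[(E)-2-hydroxy-4-[4-(tert-butyldimethylsilyloxy)phenyl]but-3-en-1-yl]-4,5-dihydrofuran-3-carboxylate | CC(C)(C)[Si](C)(C)OC[C@H]1C(C(=O)OC)=C(CC(O)/C=C/c2ccc(O[Si](C)(C)C(C)(C)C)cc2)O[C@@H]1c1ccc(O[Si](C)(C)C(C)(C)C)c(O[Si](C)(C)C(C)(C)C)c1
F5 | step 11 | methyl (4R,5S)-5-[3,4-bis(tert-butyldimethylsilyloxy)phenyl]-4-[(tert-butyldimethylsilyloxy)methyl]-2-[(E)-4-[4-(tert-butyldimethylsilyloxy)phenyl]-2-oxobut-3-en-1-yl]-4,5-dihydrofuran-3-carboxylate | CC(C)(C)[Si](C)(C)OC[C@H]1C(C(=O)OC)=C(CC(=O)/C=C/c2ccc(O[Si](C)(C)C(C)(C)C)cc2)O[C@@H]1c1ccc(O[Si](C)(C)C(C)(C)C)c(O[Si](C)(C)C(C)(C)C)c1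
F6 | step 11 | methyl (4R,5S)-5-[3,4-bis(tert-butyldimethylsilyloxy)phenyl]-4-(hydroxymethyl)-2-[(E)-4-[4-(tert-butyldimethylsilyloxy)phenyl]-2-oxobut-3-en-1-yl]-4,5-dihydrofuran-3-carboxylate | OC[C@H]1C(C(=O)OC)=C(CC(=O)/C=C/c2ccc(O[Si](C)(C)C(C)(C)C)cc2)O[C@@H]1c1ccc(O[Si](C)(C)C(C)(C)C)c(O[Si](C)(C)C(C)(C)C)c1
F7 | step 14 | 6-(bromomethyl)-2,2-dimethyl-4H-1,3-dioxin-4-one | BrCC1=CC(=O)OC(C)(C)O1
F8 | step 16 | 6-{2-[(2S,3S)-2-[3,4-bis(tert-butyldimethylsilyloxy)phenyl]-4-oxo-6-[(E)-2-[4-(tert-butyldimethylsilyloxy)phenyl]ethenyl]-2,3-dihydro-4H-furo[3,2-c]pyran-3-yl]-2-oxoethyl}-2,2-dimethyl-4H-1,3-dioxin-4-one | O=C(CC1=CC(=O)OC(C)(C)O1)[C@H]1c2c(cc(/C=C/c3ccc(O[Si](C)(C)C(C)(C)C)cc3)oc2=O)O[C@@H]1c1ccc(O[Si](C)(C)C(C)(C)C)c(O[Si](C)(C)C(C)(C)C)c1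
A1 | alternative 1 | (2S,3S)-2-[3,4-bis(tert-butyldimethylsilyloxy)phenyl]-3-[4-(methoxymethoxy)-2-oxo-2H-pyran-6-yl]-6-[(E)-2-[4-(tert-butyldimethylsilyloxy)phenyl]ethenyl]-2,3-dihydro-4H-furo[3,2-c]pyran-4-one | COCOc1cc([C@H]2c3c(cc(/C=C/c4ccc(O[Si](C)(C)C(C)(C)C)cc4)oc3=O)O[C@@H]2c2ccc(O[Si](C)(C)C(C)(C)C)c(O[Si](C)(C)C(C)(C)C)c2)oc(=O)c1
A2 | alternative 1 | 4-hydroxy-6-[(E)-2-[4-(tert-butyldimethylsilyloxy)phenyl]ethenyl]-2H-pyran-2-one | O=c1cc(O)cc(/C=C/c2ccc(O[Si](C)(C)C(C)(C)C)cc2)o1
A3 | alternative 1 | 4-(methoxymethoxy)-2-oxo-2H-pyran-6-carbaldehyde | COCOc1cc(C=O)oc(=O)c1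
A4 | alternative 1 | [3,4-bis(tert-butyldimethylsilyloxy)benzyl]dimethylsulfonium bromide (a chiral sulfide would take the place of dimethyl sulfide in an enantioselective version) | C[S+](C)Cc1ccc(O[Si](C)(C)C(C)(C)C)c(O[Si](C)(C)C(C)(C)C)c1.[Br-]
A5 | alternative 2 | methyl (2S,3S)-2-(3,4-diacetoxyphenyl)-6-methyl-4-oxo-2,3-dihydro-4H-furo[3,2-c]pyran-3-carboxylate | COC(=O)[C@H]1c2c(cc(C)oc2=O)O[C@@H]1c1ccc(OC(C)=O)c(OC(C)=O)c1
A6 | alternative 2 | (2S)-2-(3,4-diacetoxyphenyl)-7-methyl-2,3-dihydro-4H,5H-pyrano[3,2-c]pyran-4,5-dione | CC1=CC2=C(C(=O)C[C@@H](c3ccc(OC(C)=O)c(OC(C)=O)c3)O2)C(=O)O1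
A7 | alternative 3 | methyl (2S,3S)-2-[3,4-bis(tert-butyldimethylsilyloxy)phenyl]-4-oxo-6-[(E)-2-[4-(tert-butyldimethylsilyloxy)phenyl]ethenyl]-7-(trimethylsilyl)-2,3-dihydro-4H-furo[3,2-c]pyran-3-carboxylate | COC(=O)[C@H]1c2c(c([Si](C)(C)C)c(/C=C/c3ccc(O[Si](C)(C)C(C)(C)C)cc3)oc2=O)O[C@@H]1c1ccc(O[Si](C)(C)C(C)(C)C)c(O[Si](C)(C)C(C)(C)C)c1
A8 | alternative 3 | (4S,5S)-5-[3,4-bis(tert-butyldimethylsilyloxy)phenyl]-4-(methoxycarbonyl)-4,5-dihydrofuran-3-carboxylic acid | COC(=O)[C@H]1C(C(=O)O)=CO[C@@H]1c1ccc(O[Si](C)(C)C(C)(C)C)c(O[Si](C)(C)C(C)(C)C)c1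
A9 | alternative 3 | (E)-tert-butyldimethyl{4-[4-(trimethylsilyl)but-1-en-3-yn-1-yl]phenoxy}silane | C[Si](C)(C)C#C/C=C/c1ccc(O[Si](C)(C)C(C)(C)C)cc1
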